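## The problem

Target 21 is a linear tridepside. Three benzoate rings are joined head to tail by two aryl ester bonds: ring A carries the free carboxyl (C1), a methoxy group (C2), methyls (C3, C6) and the ester oxygen (C4); ring B is fully substituted (C1 carbonyl, C2 OMe, C3/C5/C6 Me, C4 oxygen); ring C is a 2,4-dihydroxy-3,6-dimethylbenzoyl unit. There are no stereocentres, so the difficulty is steric and chemoselective rather than spatial. Both ester carbonyls have two ortho substituents (ring B C1 between C2–OMe and C6–Me, ring C C1 between C2–OH and C6–Me), and the ring B oxygen at C4 sits between two methyl groups, so ordinary acyl transfer is slow at each junction. All three rings share one 2-methylresorcinol pattern but use their two oxygens differently (OMe and O-acyl in rings A and B, two free OH in ring C), so chemically similar oxygens must be told apart ring by ring. The aryl esters will not survive hydroxide, alkoxide or hard nucleophiles, so the ring A acid and the ring C phenols should be unmasked last under neutral conditions. The feature that opens the structure is the ring B carboxyl carbon: it is bonded to ring B C1 on one side and to the ring A oxygen at C4 on the other, so both of its bonds can be made from carbon monoxide at palladium instead of by activating a hindered benzoic acid. Ring B C1 is also the only hydrogen-bearing carbon of the corresponding pentasubstituted phenol and lies para to its hydroxyl, so the aryl iodide needed is regiochemically unambiguous.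

## Retrosynthesis

**Unmasking.** Target 21 is traced to the tribenzyl compound 20 by cutting three benzyl–oxygen bonds (the ring A ester and the two ring C ethers). Hydrogenolysis is neutral and non-nucleophilic, which is what the two depside links require. Methyl or silyl masking would need nucleophiles, Lewis acids or fluoride in the presence of two aryl esters.

**Ring B–ring C ester.** 20 is cut at the bond between the ring C carbonyl and the ring B oxygen at C4, giving phenol 16 and acid 18. Ring C is the simplest piece and is best added last. Its acid 18 is electron-rich and doubly ortho-substituted, so its mixed trifluoroacetic anhydride 19 ionises readily to a linear acylium ion that a flanked phenol can reach. The forward step must leave the A–B aryl ester and the benzyl groups intact. Phenol 16 comes from acetal 15 by acid hydrolysis.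

**Ring A–ring B ester (key cut).** 15 is cut at two bonds at once: ring B C1 to the carbonyl carbon, and the carbonyl carbon to the ring A oxygen. This gives aryl iodide 8, phenol 13 and carbon monoxide 14. The neighbouring cut of only the C–O bond would need the acid of ring B to be activated between an OMe and a Me group while carrying an acid-labile acetal. The carbonylative cut moves both bond formations to palladium, one atom away from the crowded ring carbon. The precursors are much simpler, a monocyclic iodide and a monocyclic phenol. The forward reaction needs a single free phenol (hence MOM on ring B and a benzyl ester on ring A) and CO insertion faster than any direct coupling.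

**Ring B iodide.** 8 is traced through phenol 7 (MOM protection) to phenol 6 (iodination at the only free ring position). 6 comes from aldehyde 4 by reducing the formyl group to the methyl that becomes ring B C5. 4 comes from dihydroxyaldehyde 3 by methylating the hydroxyl para to the formyl group. Differentiating the two oxygens at the aldehyde stage is preferred to doing so after the formyl group has become a methyl group, because the ortho hydroxyl of 3 is held in a hydrogen bond while the para hydroxyl is free and more acidic. That innate preference is exactly the pattern ring B needs.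

**Ring A phenol.** 13 needs the opposite pattern (OMe ortho to the carbonyl, free OH para). It is traced to MOM ether 12 and acid 11 (carboxylate benzylation), then to aldehyde 10 (Pinnick oxidation), to 9 (methylation of the chelated hydroxyl) and to 3 (MOM protection of the reactive para hydroxyl). The temporary acetal costs steps but turns the same innate selectivity to the opposite outcome.

**Ring C acid and the common aldehyde.** 18 comes from aldehyde 17 by Pinnick oxidation, and 17 from 3 by double benzylation. Aldehyde 3 is traced to the symmetric diol 1 by cutting the formyl C–C bond. The two positions open to formylation are equivalent, so one commercial arene supplies all three rings.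

## Roads not taken

**Alternative 1:** Here ring C itself is disconnected (its bonds C1–C2, C2–C3 and C4–C5). The product A1, the benzyl ester of 21 with a triisopropylsilyl group on the ring C 4-oxygen, would arise from diazo ketone A2 and the silyl ynol ether A3. A2 is the A–B depside whose ring B oxygen carries an (E)-5-diazo-3-methyl-4-oxopent-2-enoyl ester. Irradiation would trigger a Wolff rearrangement to a vinylketene, (2+2) addition to A3, four-electron ring opening and six-electron electrocyclisation (a Danheiser benzannulation).
- Merits: the polarity of ynol ether and ketene fixes the whole ring C substitution pattern without isomers. The B–C ester is made by acylating the flanked ring B phenol with a small acyclic acid, not with a doubly ortho-substituted benzoic acid. On that bond this road is better than the chosen plan, which has only the acylium mechanism of step 15 to set against it.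
- Weak points: two aryl esters are exposed to ultraviolet light, where photo-Fries rearrangement competes. A diazo ketone conjugated to an enoate is prone to dipolar self-addition. The vinylketene carries an electron-withdrawing ester at its terminus. Making A2 needs several steps on advanced material.
- Comparison: it spends the key step on the cheapest ring, which the chosen plan gets from aldehyde 3 in two steps by way of 17 and 18. It leaves the A–B ester, the harder junction, to classical acylation of the ring B acid.

**Alternative 2:** The cut is at ring A C1–carboxyl and C6–CH2. Product A4, benzyl 6-[2-(benzyloxy)-2-oxoethyl]-2-methoxy-4-(methoxymethoxy)-3-methylbenzoate, would come from silyl triflate A5 and dibenzyl malonate A6. CsF would release the C1–C6 aryne. The malonate carbanion would add at C6, away from the methoxy group, and the aryl anion at C1 would attack an ester carbonyl and fragment, inserting the aryne into a C–C bond of A6.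
- Merits: both ortho substituents of ring A are installed in one mild step with regiocontrol from the methoxy group. The ring A carboxyl arrives directly as its benzyl ester. That is neater than the five functional-group steps the chosen plan spends on 13.
- Weak points: C6 ends up bearing CH2CO2Bn, not CH3. The two benzyl esters must then be distinguished and an arylacetic acid protodecarboxylated, which is not a facile reaction. A5 is a heavily substituted ortho-silyl aryl triflate that needs its own multistep preparation.
- Comparison: none of the difficult bonds (the two hindered depside links and the fully substituted ring B) is addressed. The chosen plan solves ring A with routine chemistry from 3 and reserves its key step for the most hindered junction.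

**Alternative 3:** The cut is at ring B C3–C4 and C1–C6. Product A7, benzyl 4-[(2,4-dihydroxy-3,5,6-trimethylbenzoyl)oxy]-2-methoxy-3,6-dimethylbenzoate, would come from the bis(trimethylsilyloxy)diene A8 and (E)-3-methoxy-2-methylbut-2-enoyl chloride A9 under TiCl4. A8 would be made from the ring A aryl 3-oxopentanoate A10. The diene terminus would be acylated, the central carbon would add to the enol ether carbon with loss of methanol, and the ring would aromatise.
- Merits: the fully substituted ring is created in one step with the A–B ester already in place, so the hindered ring B acid is never made or activated. In that respect it matches the chosen plan. It also forms two C–C bonds and a ring at once, which the chosen plan does not.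
- Weak points: A7 has both ring B hydroxyls free, whereas the target needs OMe at C2 (chelated and flanked) and the ring C ester at C4. Methylating the chelated hydroxyl with base in the presence of aryl esters invites acyl migration and cleavage, and the alternative is a protect, methylate, deprotect detour. Aryl β-keto esters such as A10 expel phenoxide to give acylketenes on enolisation, so the preparation of A8 is uncertain. If the two electrophilic carbons of A9 are taken in the opposite order, a 2,6-dihydroxy isomer results.
- Comparison: the chosen plan inherits every ring position from diol 1 and from the single free carbon of 6, and settles the oxygen pattern early on small molecules.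

Key step: step 11

## Route

Assumption: 2,5-dimethylbenzene-1,3-diol 1 and carbon monoxide 14 are taken as the commercial starting materials; every ring carbon of the target derives from 1.

Step 1
Reactants: 1 2,5-dimethylbenzene-1,3-diol
Product: 3 2,4-dihydroxy-3,6-dimethylbenzaldehyde, via aryl iminium chloride 2 (not isolated)
Conditions: POCl3, DMF, 0 °C to rt; then H2O, 50 °C
Reagents that add atoms: N,N-dimethylformamide CN(C)C=O; water O
Why: Vilsmeier–Haack formylation; the chloroiminium ion attacks ortho to one hydroxyl and para to the other, the two such positions of the symmetric diol are equivalent, the iminium product 2 is deactivated towards a second attack, and hydrolysis releases the aldehyde.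

Step 2
Reactants: 3 2,4-dihydroxy-3,6-dimethylbenzaldehyde
Product: 4 2-hydroxy-4-methoxy-3,6-dimethylbenzaldehyde
Conditions: MeI (1.05 equiv), K2CO3, acetone, rt
Reagents that add atoms: iodomethane CI
Why: Williamson etherification; the hydroxyl para to the formyl group is free and the more acidic, while the ortho hydroxyl is hydrogen-bonded to the carbonyl and flanked on both sides, so one equivalent of MeI with a weak base should alkylate the para oxygen.

Step 3
Reactants: 4 2-hydroxy-4-methoxy-3,6-dimethylbenzaldehyde
Product: 6 3-methoxy-2,5,6-trimethylphenol, via benzylic alcohol 5 (not isolated)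
Conditions: H2 (3 bar), 10% Pd/C, AcOH, cat. HCl, rt
Reagents that add atoms: none
Why: Catalytic hydrogenation of the aldehyde to the benzylic alcohol 5 followed by acid-assisted hydrogenolysis of its electron-rich benzylic C–O bond, the standard formyl-to-methyl conversion of hydroxybenzaldehydes; nothing else in the molecule is reducible.

Step 4
Reactants: 6 3-methoxy-2,5,6-trimethylphenol
Product: 7 4-iodo-3-methoxy-2,5,6-trimethylphenol
Conditions: NIS, MeCN, 0 °C to rt, dark
Reagents that add atoms: N-iodosuccinimide O=C1CCC(=O)N1I
Why: Electrophilic aromatic iodination; the ring has a single hydrogen-bearing carbon, which is para to the hydroxyl and ortho to the methoxy group, so the site is both unique and strongly activated.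

Step 5
Reactants: 7 4-iodo-3-methoxy-2,5,6-trimethylphenol
Product: 8 1-iodo-2-methoxy-4-(methoxymethoxy)-3,5,6-trimethylbenzene
Conditions: NaH, MOMCl, DMF, 0 °C to rt
Reagents that add atoms: chloromethyl methyl ether COCCl
Why: O-alkylation of the sodium phenoxide with a very reactive electrophile (MOM ether formation); irreversible deprotonation overcomes the two flanking methyl groups and the aryl iodide is inert.

Step 6
Reactants: 3 2,4-dihydroxy-3,6-dimethylbenzaldehyde
Product: 9 2-hydroxy-4-(methoxymethoxy)-3,6-dimethylbenzaldehyde
Conditions: MOMCl (1.1 equiv), K2CO3, acetone, 0 °C to rt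
Reagents that add atoms: chloromethyl methyl ether COCCl
Why: Selective MOM ether formation at the free, more acidic para hydroxyl for the same reason as in step 2; the chelated ortho hydroxyl stays untouched under weak base.

Step 7
Reactants: 9 2-hydroxy-4-(methoxymethoxy)-3,6-dimethylbenzaldehyde
Product: 10 2-methoxy-4-(methoxymethoxy)-3,6-dimethylbenzaldehyde
Conditions: MeI (excess), K2CO3, DMF, 50 °C
Reagents that add atoms: iodomethane CI
Why: Williamson methylation of the remaining chelated hydroxyl, which needs excess MeI in warm DMF; the acetal and the aldehyde are stable to carbonate.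

Step 8
Reactants: 10 2-methoxy-4-(methoxymethoxy)-3,6-dimethylbenzaldehyde
Product: 11 2-methoxy-4-(methoxymethoxy)-3,6-dimethylbenzoic acid
Conditions: NaClO2, NaH2PO4, 2-methylbut-2-ene, t-BuOH/H2O, rt
Reagents that add atoms: sodium chlorite [Na+].[O-]Cl=O
Why: Pinnick oxidation; chlorous acid oxidises even a doubly ortho-substituted aldehyde, the buffered pH spares the acetal, and the alkene scavenger removes hypochlorous acid before it can chlorinate the activated C5–H.

Step 9
Reactants: 11 2-methoxy-4-(methoxymethoxy)-3,6-dimethylbenzoic acid
Product: 12 benzyl 2-methoxy-4-(methoxymethoxy)-3,6-dimethylbenzoate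
Conditions: BnBr, K2CO3, DMF, rt
Reagents that add atoms: benzyl bromide BrCc1ccccc1
Why: Carboxylate O-alkylation (SN2 at the benzylic carbon); the two ortho substituents that would block a Fischer esterification do not hinder it.

Step 10
Reactants: 12 benzyl 2-methoxy-4-(methoxymethoxy)-3,6-dimethylbenzoate
Product: 13 benzyl 4-hydroxy-2-methoxy-3,6-dimethylbenzoate
Conditions: HCl (cat.), MeOH, 50 °C
Reagents that add atoms: none
Why: Acid-catalysed acetal exchange with methanol removes the MOM group and traps the methoxymethyl cation as dimethoxymethane; the doubly ortho-substituted benzyl ester resists acid-catalysed transesterification.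

Step 11
Reactants: 8 1-iodo-2-methoxy-4-(methoxymethoxy)-3,5,6-trimethylbenzene; 13 benzyl 4-hydroxy-2-methoxy-3,6-dimethylbenzoate; 14 carbon monoxide
Product: 15 benzyl 2-methoxy-4-{[2-methoxy-4-(methoxymethoxy)-3,5,6-trimethylbenzoyl]oxy}-3,6-dimethylbenzoate
Conditions: CO (3 bar), Pd(OAc)2 (5 mol %), Xantphos (6 mol %), K3PO4, toluene, 100 °C
Reagents that add atoms: none
Why: Pd(OAc)2 is reduced in situ to zerovalent palladium, which adds oxidatively to the C–I bond of 8, the weakest bond present. Coordination and migratory insertion of carbon monoxide 14 then give an aroyl complex of divalent palladium; the C2 methoxy and C6 methyl groups help insertion because it moves the metal one atom away from the crowded ring carbon. The phenoxide of 13, formed by K3PO4, displaces iodide on palladium, and C(acyl)–O reductive elimination releases 15 and regenerates zerovalent palladium. The closest known reaction type is the palladium-catalysed aryloxycarbonylation of aryl iodides with CO and phenols, a reaction type that tolerates ortho-substituted aryl halides. No ring is closed and no stereocentre is formed. The selectivity needed is chemoselectivity: CO insertion must outrun direct aryl–oxygen coupling and hydrodeiodination, and ester-forming elimination must outrun decarbonylation. This is secured because an aryl–palladium flanked by two ortho groups is slow to form a diaryl ether but quick to insert CO, the wide bite angle of Xantphos favours the acyl species and its reductive elimination, no alcohol or amine is present as a hydride source, and 13 is the only nucleophile since the ring B oxygen is a MOM acetal and the ring A carboxyl a benzyl ester, both inert to phosphate at 100 °C.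

Step 12
Reactants: 15 benzyl 2-methoxy-4-{[2-methoxy-4-(methoxymethoxy)-3,5,6-trimethylbenzoyl]oxy}-3,6-dimethylbenzoate
Product: 16 benzyl 4-[(4-hydroxy-2-methoxy-3,5,6-trimethylbenzoyl)oxy]-2-methoxy-3,6-dimethylbenzoate
Conditions: 3 M HCl (aq), THF, 45 °C
Reagents that add atoms: none
Why: Acid hydrolysis of the aryl MOM acetal; the benzyl ester and the new aryl ester are each shielded by two ortho substituents and should withstand dilute aqueous acid, and no alcohol solvent is present that could exchange the aryl ester.

Step 13
Reactants: 3 2,4-dihydroxy-3,6-dimethylbenzaldehyde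
Product: 17 2,4-bis(benzyloxy)-3,6-dimethylbenzaldehyde
Conditions: BnBr (2.5 equiv), K2CO3, DMF, 60 °C
Reagents that add atoms: benzyl bromide BrCc1ccccc1
Why: Double Williamson benzylation; excess BnBr and warming in DMF are needed so that the chelated ortho hydroxyl is alkylated as well as the para one.

Step 14
Reactants: 17 2,4-bis(benzyloxy)-3,6-dimethylbenzaldehyde
Product: 18 2,4-bis(benzyloxy)-3,6-dimethylbenzoic acid
Conditions: NaClO2, NaH2PO4, 2-methylbut-2-ene, t-BuOH/THF/H2O, rt
Reagents that add atoms: sodium chlorite [Na+].[O-]Cl=O
Why: Pinnick oxidation as in step 8; the benzyl ethers are inert and the scavenger protects the electron-rich ring from chlorination.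

Step 15
Reactants: 18 2,4-bis(benzyloxy)-3,6-dimethylbenzoic acid; 16 benzyl 4-[(4-hydroxy-2-methoxy-3,5,6-trimethylbenzoyl)oxy]-2-methoxy-3,6-dimethylbenzoate
Product: 20 benzyl 4-[(4-{[2,4-bis(benzyloxy)-3,6-dimethylbenzoyl]oxy}-2-methoxy-3,5,6-trimethylbenzoyl)oxy]-2-methoxy-3,6-dimethylbenzoate, via mixed trifluoroacetic anhydride 19 (not isolated)
Conditions: (CF3CO)2O, toluene, 0 °C to rt
Reagents that add atoms: none
Why: Trifluoroacetic anhydride esterification, the classical depside coupling; the mixed anhydride 19 of an electron-rich 2,6-disubstituted benzoic acid ionises to a linear acylium ion that the flanked phenol of 16 can reach, and the benzyl ethers, the benzyl ester and the A–B aryl ester should tolerate brief exposure to trifluoroacetic acid in toluene.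

Step 16
Reactants: 20 benzyl 4-[(4-{[2,4-bis(benzyloxy)-3,6-dimethylbenzoyl]oxy}-2-methoxy-3,5,6-trimethylbenzoyl)oxy]-2-methoxy-3,6-dimethylbenzoate
Product: 21 4-[(4-{[2,4-dihydroxy-3,6-dimethylbenzoyl]oxy}-2-methoxy-3,5,6-trimethylbenzoyl)oxy]-2-methoxy-3,6-dimethylbenzoic acid
Conditions: H2 (1 atm), 10% Pd/C, EtOAc, rt
Reagents that add atoms: none
Why: Hydrogenolysis of the benzyl ester and the two benzyl aryl ethers over palladium under neutral conditions in a non-nucleophilic solvent; the aryl esters, methyl ethers and arene rings are not affected.

## Compound list

1 | 2,5-dimethylbenzene-1,3-diol | Cc1cc(O)c(C)c(O)c1 | starting material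
2 | N-[(2,4-dihydroxy-3,6-dimethylphenyl)methylidene]-N-methylmethanaminium chloride | C[N+](C)=Cc1c(C)cc(O)c(C)c1O.[Cl-] | intermediate
3 | 2,4-dihydroxy-3,6-dimethylbenzaldehyde | Cc1cc(O)c(C)c(O)c1C=O | intermediate
4 | 2-hydroxy-4-methoxy-3,6-dimethylbenzaldehyde | COc1cc(C)c(C=O)c(O)c1C | intermediate
5 | 2-(hydroxymethyl)-5-methoxy-3,6-dimethylphenol | COc1cc(C)c(CO)c(O)c1C | intermediate
6 | 3-methoxy-2,5,6-trimethylphenol | COc1cc(C)c(C)c(O)c1C | intermediate
7 | 4-iodo-3-methoxy-2,5,6-trimethylphenol | COc1c(I)c(C)c(C)c(O)c1C | intermediate
8 | 1-iodo-2-methoxy-4-(methoxymethoxy)-3,5,6-trimethylbenzene | COCOc1c(C)c(C)c(I)c(OC)c1C | intermediate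
9 | 2-hydroxy-4-(methoxymethoxy)-3,6-dimethylbenzaldehyde | COCOc1cc(C)c(C=O)c(O)c1C | intermediate
10 | 2-methoxy-4-(methoxymethoxy)-3,6-dimethylbenzaldehyde | COCOc1cc(C)c(C=O)c(OC)c1C | intermediate
11 | 2-methoxy-4-(methoxymethoxy)-3,6-dimethylbenzoic acid | COCOc1cc(C)c(C(=O)O)c(OC)c1C | intermediate
12 | benzyl 2-methoxy-4-(methoxymethoxy)-3,6-dimethylbenzoate | COCOc1cc(C)c(C(=O)OCc2ccccc2)c(OC)c1C | intermediate
13 | benzyl 4-hydroxy-2-methoxy-3,6-dimethylbenzoate | COc1c(C)c(O)cc(C)c1C(=O)OCc1ccccc1 | intermediate
14 | carbon monoxide | [C-]#[O+] | starting material
15 | benzyl 2-methoxy-4-{[2-methoxy-4-(methoxymethoxy)-3,5,6-trimethylbenzoyl]oxy}-3,6-dimethylbenzoate | COCOc1c(C)c(C)c(C(=O)Oc2cc(C)c(C(=O)OCc3ccccc3)c(OC)c2C)c(OC)c1C | intermediate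
16 | benzyl 4-[(4-hydroxy-2-methoxy-3,5,6-trimethylbenzoyl)oxy]-2-methoxy-3,6-dimethylbenzoate | COc1c(C)c(O)c(C)c(C)c1C(=O)Oc1cc(C)c(C(=O)OCc2ccccc2)c(OC)c1C | intermediate
17 | 2,4-bis(benzyloxy)-3,6-dimethylbenzaldehyde | Cc1cc(OCc2ccccc2)c(C)c(OCc2ccccc2)c1C=O | intermediate
18 | 2,4-bis(benzyloxy)-3,6-dimethylbenzoic acid | Cc1cc(OCc2ccccc2)c(C)c(OCc2ccccc2)c1C(=O)O | intermediate
19 | 2,4-bis(benzyloxy)-3,6-dimethylbenzoic trifluoroacetic anhydride | Cc1cc(OCc2ccccc2)c(C)c(OCc2ccccc2)c1C(=O)OC(=O)C(F)(F)F | intermediate
20 | benzyl 4-[(4-{[2,4-bis(benzyloxy)-3,6-dimethylbenzoyl]oxy}-2-methoxy-3,5,6-trimethylbenzoyl)oxy]-2-methoxy-3,6-dimethylbenzoate | COc1c(C)c(OC(=O)c2c(C)c(C)c(OC(=O)c3c(C)cc(OCc4ccccc4)c(C)c3OCc3ccccc3)c(C)c2OC)cc(C)c1C(=O)OCc1ccccc1 | intermediate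
21 | 4-[(4-{[2,4-dihydroxy-3,6-dimethylbenzoyl]oxy}-2-methoxy-3,5,6-trimethylbenzoyl)oxy]-2-methoxy-3,6-dimethylbenzoic acid | COc1c(C)c(OC(=O)c2c(C)c(C)c(OC(=O)c3c(C)cc(O)c(C)c3O)c(C)c2OC)cc(C)c1C(=O)O | target

## Step count and least certain steps

Total step count: 16. Longest linear sequence: 10 steps (steps 1, 6, 7, 8, 9, 10, 11, 12, 15, 16).

**Step 11 (key step).** Oxidative addition and CO insertion should proceed, but capture of the crowded aroyl–palladium species by a phenoxide that is weakened by its para ester may be slow. Reduction of the C–I bond or precipitation of the catalyst as palladium metal could then overtake ester formation. Fallback, which gives up the carbonylation but keeps the same two fragments: from 8, iodine–lithium exchange with n-BuLi in THF at −78 °C and a CO2 quench would give 2-methoxy-4-(methoxymethoxy)-3,5,6-trimethylbenzoic acid F1 after brief acidification with cold dilute HCl. The neutral chloroenamine reagent 1-chloro-N,N,2-trimethylprop-1-en-1-amine would convert F1 into 2-methoxy-4-(methoxymethoxy)-3,5,6-trimethylbenzoyl chloride F2 without touching the acetal. F2 would acylate the sodium phenoxide of 13 (NaH, THF, heating), returning to the route at 15.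

**Step 15.** Acylation of a phenol flanked by two methyl groups by a doubly ortho-substituted acyl donor may be slow. Trifluoroacetylation of the phenol, or acid-induced loss of the benzyl ether next to the acylium centre, could then compete on a valuable late intermediate. Fallback, which changes the order of assembly so that the hindered ester is forced on a small, robust fragment: from 18, oxalyl chloride and catalytic DMF would give 2,4-bis(benzyloxy)-3,6-dimethylbenzoyl chloride F3 in CH2Cl2. F3 would acylate the sodium phenoxide of 7 (NaH, THF, reflux, excess reagent permissible) to give 4-iodo-3-methoxy-2,5,6-trimethylphenyl 2,4-bis(benzyloxy)-3,6-dimethylbenzoate F4 as a compact aryl iodide. Carbonylative coupling of F4 with 13 and 14 under the conditions of step 11 would deliver 20 directly; the B–C ester is shielded from phenoxide exchange by its four ortho substituents. The route is rejoined at 20, and steps 5 and 12 become unnecessary.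

**Step 4.** The electron-rich, fully substituted phenol may be oxidised by the iodinating agent instead of substituted, or the product may lose iodine under traces of acid and light. Fallback, which masks the phenol before halogenation: from 6, NaH and MOMCl would give 1-methoxy-3-(methoxymethoxy)-2,4,5-trimethylbenzene F5 in DMF. The aryl ether F5 is far less prone to oxidation than the free phenol, and its single ring hydrogen is still para to one oxygen and ortho to the other. Iodination of F5 with NIS in MeCN would then give 8, where the route is rejoined.

**Step 2.** Discrimination between the two hydroxyls rests on acidity and hydrogen bonding, not on a blocking group, so over-methylation alongside unreacted diol is the likely failure. Fallback: from 3, exhaustive methylation (excess MeI, K2CO3, DMF) would give 2,4-dimethoxy-3,6-dimethylbenzaldehyde F6 with no selectivity to control. BCl3 in CH2Cl2 at low temperature would then cleave only the methyl ether of F6 that lies ortho to the formyl group, directed by boron chelation between the carbonyl and the ortho oxygen. Aqueous work-up gives 4 and rejoins the route there.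

**Step 8.** Hypochlorous acid that escapes the scavenger may chlorinate C5–H, which is ortho to the acetal oxygen and para to the methoxy group, and the acidic buffer may partly cleave the acetal. Fallback, which enters ring A at the carboxylic acid oxidation level: from 1, Kolbe–Schmitt carboxylation (KHCO3, CO2, heat, then dilute HCl) would give 2,4-dihydroxy-3,6-dimethylbenzoic acid F7 directly. Alkylation of the carboxylate of F7 with BnBr and KHCO3 in DMF would give benzyl 2,4-dihydroxy-3,6-dimethylbenzoate F8 with both phenols untouched. MOMCl and K2CO3 would protect the free para hydroxyl of F8 to give benzyl 2-hydroxy-4-(methoxymethoxy)-3,6-dimethylbenzoate F9 in acetone. Methylation of the chelated hydroxyl of F9 (MeI, K2CO3, DMF) would give 12, where the route is rejoined; steps 6 to 9 are then not needed.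

## Further compounds

F1 | step 11 | 2-methoxy-4-(methoxymethoxy)-3,5,6-trimethylbenzoic acid | COCOc1c(C)c(C)c(C(=O)O)c(OC)c1C
F2 | step 11 | 2-methoxy-4-(methoxymethoxy)-3,5,6-trimethylbenzoyl chloride | COCOc1c(C)c(C)c(C(Cl)=O)c(OC)c1C
F3 | step 15 | 2,4-bis(benzyloxy)-3,6-dimethylbenzoyl chloride | Cc1cc(OCc2ccccc2)c(C)c(OCc2ccccc2)c1C(Cl)=O
F4 | step 15 | 4-iodo-3-methoxy-2,5,6-trimethylphenyl 2,4-bis(benzyloxy)-3,6-dimethylbenzoate | COc1c(C)c(OC(=O)c2c(C)cc(OCc3ccccc3)c(C)c2OCc2ccccc2)c(C)c(C)c1I
F5 | step 4 | 1-methoxy-3-(methoxymethoxy)-2,4,5-trimethylbenzene | COCOc1c(C)c(C)cc(OC)c1C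
F6 | step 2 | 2,4-dimethoxy-3,6-dimethylbenzaldehyde | COc1cc(C)c(C=O)c(OC)c1C
F7 | step 8 | 2,4-dihydroxy-3,6-dimethylbenzoic acid | Cc1cc(O)c(C)c(O)c1C(=O)O
F8 | step 8 | benzyl 2,4-dihydroxy-3,6-dimethylbenzoate | Cc1cc(O)c(C)c(O)c1C(=O)OCc1ccccc1
F9 | step 8 | benzyl 2-hydroxy-4-(methoxymethoxy)-3,6-dimethylbenzoate | COCOc1cc(C)c(C(=O)OCc2ccccc2)c(O)c1C
A1 | alternative 1 | benzyl 4-{[4-({2-hydroxy-3,6-dimethyl-4-[(triisopropylsilyl)oxy]benzoyl}oxy)-2-methoxy-3,5,6-trimethylbenzoyl]oxy}-2-methoxy-3,6-dimethylbenzoate | COc1c(C)c(OC(=O)c2c(C)c(C)c(OC(=O)c3c(C)cc(O[Si](C(C)C)(C(C)C)C(C)C)c(C)c3O)c(C)c2OC)cc(C)c1C(=O)OCc1ccccc1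
A2 | alternative 1 | benzyl 4-{[4-{[(2E)-5-diazo-3-methyl-4-oxopent-2-enoyl]oxy}-2-methoxy-3,5,6-trimethylbenzoyl]oxy}-2-methoxy-3,6-dimethylbenzoate | COc1c(C)c(OC(=O)c2c(C)c(C)c(OC(=O)/C=C(\C)C(=O)C=[N+]=[N-])c(C)c2OC)cc(C)c1C(=O)OCc1ccccc1
A3 | alternative 1 | triisopropyl(prop-1-yn-1-yloxy)silane | CC#CO[Si](C(C)C)(C(C)C)C(C)C
A4 | alternative 2 | benzyl 6-[2-(benzyloxy)-2-oxoethyl]-2-methoxy-4-(methoxymethoxy)-3-methylbenzoate | COCOc1cc(CC(=O)OCc2ccccc2)c(C(=O)OCc2ccccc2)c(OC)c1C
A5 | alternative 2 | 3-methoxy-5-(methoxymethoxy)-4-methyl-2-(trimethylsilyl)phenyl trifluoromethanesulfonate | COCOc1cc(OS(=O)(=O)C(F)(F)F)c([Si](C)(C)C)c(OC)c1C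
A6 | alternative 2 | dibenzyl malonate | O=C(CC(=O)OCc1ccccc1)OCc1ccccc1
A7 | alternative 3 | benzyl 4-[(2,4-dihydroxy-3,5,6-trimethylbenzoyl)oxy]-2-methoxy-3,6-dimethylbenzoate | COc1c(C)c(OC(=O)c2c(C)c(C)c(O)c(C)c2O)cc(C)c1C(=O)OCc1ccccc1
A8 | alternative 3 | benzyl 4-{[1,3-bis(trimethylsilyloxy)penta-1,3-dien-1-yl]oxy}-2-methoxy-3,6-dimethylbenzoate (double-bond geometry not defined) | CC=C(O[Si](C)(C)C)C=C(O[Si](C)(C)C)Oc1cc(C)c(C(=O)OCc2ccccc2)c(OC)c1C
A9 | alternative 3 | (2E)-3-methoxy-2-methylbut-2-enoyl chloride | CO/C(C)=C(C)/C(=O)Cl
A10 | alternative 3 | benzyl 2-methoxy-3,6-dimethyl-4-[(3-oxopentanoyl)oxy]benzoate | CCC(=O)CC(=O)Oc1cc(C)c(C(=O)OCc2ccccc2)c(OC)c1C
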